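## Retrosynthetic overview

1. The target is an unsymmetrical methylene-bis(acylphloroglucinol). The cut lies between the bridging CH2, which stays on the isovaleryl ring (ring A), and the ring carbon of the isobutyryl ring (ring B).
2. Enabling feature: on ring A the CH2 carbon stands between two free phenolic OH groups, so ring A–CH2–X is a latent o-quinone methide (exocyclic C=CH2 next to a ring C=O). On ring B the bonding carbon is the only ring C–H, ortho to two OH groups and para to the OMe group, and is the most nucleophilic carbon of that ring.
3. The key step is a biomimetic, protecting-group-free cross-coupling of two monomers as the last step: the Mannich base of monomer A (X = NMe2, lost in the same operation) plus free monomer B.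
4. Each monomer comes from 2-methylphloroglucinol by the same four operations: C-acylation, 4,6-di-O-benzylation, methylation of the remaining chelated 2-OH, and hydrogenolysis.
5. No ring is formed in the route. Both benzene rings are bought with 2-methylphloroglucinol.

Key step: step 10

Remark: the target has no stereocentre and no hindered axis, so it is achiral and no step has to control configuration.

## Route

Step 1
Reactants: 1 2-methylphloroglucinol (2-methylbenzene-1,3,5-triol); 2 isovaleryl chloride (3-methylbutanoyl chloride)
Product: 3 1-(2,4,6-trihydroxy-3-methylphenyl)-3-methylbutan-1-one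
Conditions: AlCl3 (3.5 equiv), CH2Cl2–PhNO2, 0 → 45 °C; then 1 M HCl
Reagents that add atoms: none
Why: Friedel–Crafts C-acylation of a phloroglucinol, in which the two free ring carbons of 1 are equivalent by symmetry and the first acyl group deactivates the ring, so a single monoketone should form and no stereocentre arises.

Step 2
Reactants: 3 1-(2,4,6-trihydroxy-3-methylphenyl)-3-methylbutan-1-one
Product: 4 1-[4,6-bis(benzyloxy)-2-hydroxy-3-methylphenyl]-3-methylbutan-1-one
Conditions: BnBr (2.1 equiv), K2CO3 (2.2 equiv), DMF, 0 °C → rt
Reagents that add atoms: benzyl bromide, BrCc1ccccc1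
Why: Williamson etherification under steric and chelation control, in which the unchelated, most acidic 4-OH and the less crowded 6-OH (next to the ring C–H) react, while the 2-OH, held between the C3 methyl and the acyl group, stays hydrogen-bonded to the ketone, as is usual in the partial alkylation of 3-methylphloroacylphenones.

Step 3
Reactants: 4 1-[4,6-bis(benzyloxy)-2-hydroxy-3-methylphenyl]-3-methylbutan-1-one
Product: 5 1-[4,6-bis(benzyloxy)-2-methoxy-3-methylphenyl]-3-methylbutan-1-one
Conditions: MeI (3 equiv), K2CO3 (2 equiv), DMF, 40 °C, closed vessel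
Reagents that add atoms: iodomethane, CI
Why: Williamson O-methylation of the last, chelated phenol, which yields to an excess of the small electrophile in a dipolar solvent, while K2CO3 is too weak to enolise the ketone.

Step 4
Reactants: 5 1-[4,6-bis(benzyloxy)-2-methoxy-3-methylphenyl]-3-methylbutan-1-one
Product: 6 1-(4,6-dihydroxy-2-methoxy-3-methylphenyl)-3-methylbutan-1-one (monomer A)
Conditions: H2 (1 atm), 10% Pd/C, EtOAc–MeOH, rt
Reagents that add atoms: none
Why: Catalytic hydrogenolysis of aryl benzyl ethers, which leaves the electron-rich aryl ketone and the methyl ether untouched at 1 atm and, unlike the cleavage of acetal-type groups, releases no formaldehyde that could bridge the nucleophilic ring.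

Step 5
Reactants: 6 1-(4,6-dihydroxy-2-methoxy-3-methylphenyl)-3-methylbutan-1-one
Product: 7 1-{3-[(dimethylamino)methyl]-2,4-dihydroxy-6-methoxy-5-methylphenyl}-3-methylbutan-1-one (Mannich base of monomer A)
Conditions: Me2NCH2NMe2 (1.5 equiv), THF, 0 °C → rt; volatiles removed at ≤ 25 °C, used crude
Reagents that add atoms: bis(dimethylamino)methane, CN(C)CN(C)C
Why: Mannich aminomethylation at the only free ring carbon of 6, which lies ortho to two OH groups and is far more nucleophilic than the ketone α-carbon, while the excess aminal and amine should return any early quinone methide to 7 and so hold back self-bridging.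

Step 6
Reactants: 1 2-methylphloroglucinol; 8 isobutyryl chloride (2-methylpropanoyl chloride)
Product: 9 2-methyl-1-(2,4,6-trihydroxy-3-methylphenyl)propan-1-one
Conditions: AlCl3 (3.5 equiv), CH2Cl2–PhNO2, 0 → 45 °C; then 1 M HCl
Reagents that add atoms: none
Why: Friedel–Crafts C-acylation as in step 1, with regiochemistry fixed by the symmetry of 1 and monoacylation secured by deactivation.

Step 7
Reactants: 9 2-methyl-1-(2,4,6-trihydroxy-3-methylphenyl)propan-1-one
Product: 10 1-[4,6-bis(benzyloxy)-2-hydroxy-3-methylphenyl]-2-methylpropan-1-one
Conditions: BnBr (2.1 equiv), K2CO3 (2.2 equiv), DMF, 0 °C → rt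
Reagents that add atoms: benzyl bromide, BrCc1ccccc1
Why: Williamson etherification with the same steric and chelation control as in step 2, which leaves the crowded, hydrogen-bonded 2-OH free.

Step 8
Reactants: 10 1-[4,6-bis(benzyloxy)-2-hydroxy-3-methylphenyl]-2-methylpropan-1-one
Product: 11 1-[4,6-bis(benzyloxy)-2-methoxy-3-methylphenyl]-2-methylpropan-1-one
Conditions: MeI (3 equiv), K2CO3 (2 equiv), DMF, 40 °C, closed vessel
Reagents that add atoms: iodomethane, CI
Why: Williamson O-methylation of the remaining chelated phenol as in step 3.

Step 9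
Reactants: 11 1-[4,6-bis(benzyloxy)-2-methoxy-3-methylphenyl]-2-methylpropan-1-one
Product: 12 1-(4,6-dihydroxy-2-methoxy-3-methylphenyl)-2-methylpropan-1-one (monomer B)
Conditions: H2 (1 atm), 10% Pd/C, EtOAc–MeOH, rt
Reagents that add atoms: none
Why: Catalytic hydrogenolysis of the two benzyl ethers as in step 4, with ketone and methyl ether inert.

Step 10
Reactants: 7 Mannich base of monomer A; 12 monomer B (1.5 equiv)
Product: 14 1-(3-{[2,6-dihydroxy-4-methoxy-3-methyl-5-(2-methylpropanoyl)phenyl]methyl}-2,4-dihydroxy-6-methoxy-5-methylphenyl)-3-methylbutan-1-one (target CNP0265841.0), via o-quinone methide 13 (not isolated)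
Conditions: slow addition of 7 to 12, 1,4-dioxane, 80 °C, Ar sparge
Reagents that add atoms: none
Why: The Mannich base sits largely as its ammonium phenolate, which on warming expels dimethylamine in a 1,4-elimination to give o-quinone methide 13, and the free ring carbon of 12 adds to the exocyclic CH2 in a conjugate (Michael/Friedel–Crafts) manner, after which tautomerisation restores both aromatic rings. The closest known reaction type is the thermal C-alkylation of phenols and acylphloroglucinols with phenolic Mannich bases through o-quinone methides, the laboratory copy of the presumed biosynthetic methylene bridging. No ring is closed and no stereocentre is formed. Site selectivity is secured because 12 has a single ring C–H, flanked by two OH groups, and because O-attack on 13 is reversible whereas C-attack ends in rearomatisation. Cross- over homo-coupling is secured because 7 is fully substituted and can act only as the CH2 donor while 12 carries no leaving group, and slow addition into an excess of 12 keeps 13 dilute, which should suppress its [4+2] self-dimerisation and ipso attack on 7. The argon stream carries off dimethylamine, which drives the elimination and removes the base that could start retro-Michael scrambling of the bridge.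

## Compound list

1 | 2-methylphloroglucinol (2-methylbenzene-1,3,5-triol) | Cc1c(O)cc(O)cc1O | starting material
2 | isovaleryl chloride (3-methylbutanoyl chloride) | CC(C)CC(=O)Cl | starting material
3 | 1-(2,4,6-trihydroxy-3-methylphenyl)-3-methylbutan-1-one | CC(C)CC(=O)c1c(O)cc(O)c(C)c1O | intermediate
4 | 1-[4,6-bis(benzyloxy)-2-hydroxy-3-methylphenyl]-3-methylbutan-1-one | CC(C)CC(=O)c1c(OCc2ccccc2)cc(OCc2ccccc2)c(C)c1O | intermediate
5 | 1-[4,6-bis(benzyloxy)-2-methoxy-3-methylphenyl]-3-methylbutan-1-one | CC(C)CC(=O)c1c(OCc2ccccc2)cc(OCc2ccccc2)c(C)c1OC | intermediate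
6 | 1-(4,6-dihydroxy-2-methoxy-3-methylphenyl)-3-methylbutan-1-one (monomer A) | CC(C)CC(=O)c1c(O)cc(O)c(C)c1OC | intermediate
7 | 1-{3-[(dimethylamino)methyl]-2,4-dihydroxy-6-methoxy-5-methylphenyl}-3-methylbutan-1-one | CC(C)CC(=O)c1c(O)c(CN(C)C)c(O)c(C)c1OC | intermediate
8 | isobutyryl chloride (2-methylpropanoyl chloride) | CC(C)C(=O)Cl | starting material
9 | 2-methyl-1-(2,4,6-trihydroxy-3-methylphenyl)propan-1-one | CC(C)C(=O)c1c(O)cc(O)c(C)c1O | intermediate
10 | 1-[4,6-bis(benzyloxy)-2-hydroxy-3-methylphenyl]-2-methylpropan-1-one | CC(C)C(=O)c1c(OCc2ccccc2)cc(OCc2ccccc2)c(C)c1O | intermediate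
11 | 1-[4,6-bis(benzyloxy)-2-methoxy-3-methylphenyl]-2-methylpropan-1-one | CC(C)C(=O)c1c(OCc2ccccc2)cc(OCc2ccccc2)c(C)c1OC | intermediate
12 | 1-(4,6-dihydroxy-2-methoxy-3-methylphenyl)-2-methylpropan-1-one (monomer B) | CC(C)C(=O)c1c(O)cc(O)c(C)c1OC | intermediate
13 | 5-hydroxy-3-methoxy-2-methyl-4-(3-methylbutanoyl)-6-methylidenecyclohexa-2,4-dien-1-one (o-quinone methide, not isolated) | C=C1C(=O)C(C)=C(OC)C(C(=O)CC(C)C)=C1O | intermediate
14 | 1-(3-{[2,6-dihydroxy-4-methoxy-3-methyl-5-(2-methylpropanoyl)phenyl]methyl}-2,4-dihydroxy-6-methoxy-5-methylphenyl)-3-methylbutan-1-one (CNP0265841.0) | COc1c(C)c(O)c(Cc2c(O)c(C)c(OC)c(C(=O)C(C)C)c2O)c(O)c1C(=O)CC(C)C | target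

## Step count and risks

Total step count: 10. Longest linear sequence: 6 (steps 1–5 and 10).

**1. Step 10.**
- **What may go wrong:** retro-Michael cleavage of the new CH2–aryl bond in the hot, amine-containing medium, followed by re-addition, would scramble the bridge towards symmetrical dimers. The quinone methide may also attack a second molecule of the Mannich base at the ipso position.
- **Fallback:** the partners carry no free OH, so no quinone methide can be re-formed. It sets out from 5 and 11 and comes back at 14.
- Vilsmeier–Haack formylation (POCl3, DMF) of the only free ring carbon of 5 would give 2,6-bis(benzyloxy)-4-methoxy-3-methyl-5-(3-methylbutanoyl)benzaldehyde F1.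
- NaBH4 at low temperature should reduce the aldehyde in preference to the hindered, di-ortho-substituted ketone, giving 1-[2,4-bis(benzyloxy)-3-(hydroxymethyl)-6-methoxy-5-methylphenyl]-3-methylbutan-1-one F2.
- A catalytic acid (for example Bi(OTf)3 in CH2Cl2) ionises this alcohol to a benzylic cation stabilised by three alkoxy groups. The cation alkylates the free ring carbon of 11 in a Friedel–Crafts benzylation to give the tetra-O-benzyl ether of the target F3.
- Hydrogenolysis (H2, Pd/C) of the four benzyl ethers gives 14.

**2. Step 5.**
- **What may go wrong:** early loss of dimethylamine while unreacted monomer is still present would bridge the monomer with itself. The Mannich base may also decompose on concentration.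
- **Fallback:** it sets out from 6 and comes back at 13, and hence at 14.
- Three-component sulfonylmethylation of 6 with formaldehyde and p-toluenesulfinic acid (aqueous HCO2H, rt) would give 1-{2,4-dihydroxy-6-methoxy-5-methyl-3-[(4-methylbenzene-1-sulfonyl)methyl]phenyl}-3-methylbutan-1-one F4. The soft sulfinate outruns the arene for the hydroxymethyl or quinone methide stage.
- This sulfone should be crystalline and storable, because sulfinate leaves only after the phenol is deprotonated.
- Mild base (aqueous NaHCO3–CH2Cl2, rt) in the presence of 12 releases 13 at room temperature, which is trapped as in step 10.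

**3. Step 2** (step 7 is the same reaction on the other ketone and shares the risk).
- **What may go wrong:** the 2-OH may be alkylated in competition with the 6-OH, and the free ring carbon of the ambident phenolate may be C-benzylated.
- **Fallback:** the regiochemical question is removed by symmetry and the methyl group is added later. It sets out from 2 and comes back at 5.
- Friedel–Crafts acylation of bought phloroglucinol F5 with 2 (AlCl3) would give 1-(2,4,6-trihydroxyphenyl)-3-methylbutan-1-one F6. Its two ortho OH groups are equivalent, so double benzylation can give only one chelated phenol, 1-[2,4-bis(benzyloxy)-6-hydroxyphenyl]-3-methylbutan-1-one F7.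
- Electrophilic iodination (NIS, cat. TFA, MeCN) should go ortho to the free OH, the less crowded of the two free ring carbons, giving 1-[4,6-bis(benzyloxy)-2-hydroxy-3-iodophenyl]-3-methylbutan-1-one F8.
- O-methylation (MeI, K2CO3, DMF) gives 1-[4,6-bis(benzyloxy)-3-iodo-2-methoxyphenyl]-3-methylbutan-1-one F9.
- Suzuki–Miyaura methylation (trimethylboroxine, Pd(OAc)2/SPhos, K3PO4, dioxane–water, 90 °C) gives 5.

## Further compounds

F1 | step 10 | 2,6-bis(benzyloxy)-4-methoxy-3-methyl-5-(3-methylbutanoyl)benzaldehyde | CC(C)CC(=O)c1c(OCc2ccccc2)c(C=O)c(OCc2ccccc2)c(C)c1OC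
F2 | step 10 | 1-[2,4-bis(benzyloxy)-3-(hydroxymethyl)-6-methoxy-5-methylphenyl]-3-methylbutan-1-one | CC(C)CC(=O)c1c(OCc2ccccc2)c(CO)c(OCc2ccccc2)c(C)c1OC
F3 | step 10 | tetra-O-benzyl ether of the target | COc1c(C)c(OCc2ccccc2)c(Cc2c(OCc3ccccc3)c(C)c(OC)c(C(=O)C(C)C)c2OCc2ccccc2)c(OCc2ccccc2)c1C(=O)CC(C)C
F4 | step 5 | 1-{2,4-dihydroxy-6-methoxy-5-methyl-3-[(4-methylbenzene-1-sulfonyl)methyl]phenyl}-3-methylbutan-1-one | CC(C)CC(=O)c1c(O)c(CS(=O)(=O)c2ccc(C)cc2)c(O)c(C)c1OC
F5 | step 2 | phloroglucinol (benzene-1,3,5-triol, bought) | Oc1cc(O)cc(O)c1
F6 | step 2 | 1-(2,4,6-trihydroxyphenyl)-3-methylbutan-1-one | CC(C)CC(=O)c1c(O)cc(O)cc1O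
F7 | step 2 | 1-[2,4-bis(benzyloxy)-6-hydroxyphenyl]-3-methylbutan-1-one | CC(C)CC(=O)c1c(O)cc(OCc2ccccc2)cc1OCc1ccccc1
F8 | step 2 | 1-[4,6-bis(benzyloxy)-2-hydroxy-3-iodophenyl]-3-methylbutan-1-one | CC(C)CC(=O)c1c(O)c(I)c(OCc2ccccc2)cc1OCc1ccccc1
F9 | step 2 | 1-[4,6-bis(benzyloxy)-3-iodo-2-methoxyphenyl]-3-methylbutan-1-one | CC(C)CC(=O)c1c(OC)c(I)c(OCc2ccccc2)cc1OCc1ccccc1
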